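## Retrosynthetic overview

- **Feature used:** 12 has a mirror plane through C1 and C4 of the central ring B. C3 and C5 of B carry the same CH2–ring A unit. In each ring A the bridge carbon on C1′ is flanked by the OH groups on C2′/C6′ and stands para to the OMe on C4′.
- **Key disconnection:** both bonds C3(B)–CH2 and C5(B)–CH2 are cut at once, as a two-directional, biomimetic o-quinone methide union. Unprotected phlorobutyrophenone 9 is the double nucleophile. Neither formaldehyde nor a ring A monomer with an open C1′–H is used.
- **Origin of the bridge carbon:** each bridge carbon arrives on ring A as a formyl carbon with three jobs. It steers ether cleavage to C2′/C6′ so that only the C4′ OMe stays (3 → 4). It blocks C1′ so that butanoyl can only enter at C3′ (4 → 5). It is then reduced to the CH2NMe2 trigger of the quinone methide (5 → 7).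
- **Rings:** no ring is formed. The three benzene rings are bought as 2,4,6-trimethoxytoluene 1 (used twice) and phloroglucinol 8, and no protecting group is used.

Key step: step 6

Remark: 12 has no stereocentre and a mirror plane in its constitution. It is achiral, its SMILES carries no stereo descriptor, and no step has to control configuration.

## Route

Step 1
Reactants: 1 2,4,6-trimethoxytoluene
Product: 3 2,4,6-trimethoxy-3-methylbenzaldehyde, via aryl iminium chloride 2 (not isolated)
Conditions: POCl3 (1.2 equiv), DMF, 0 °C to rt; then ice-water
Reagents that add atoms: N,N-dimethylformamide CN(C)C=O; water O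
Why: Vilsmeier–Haack formylation, in which the two open positions of the electron-rich arene 1 are equivalent, so a single aldehyde should result, and the new formyl group deactivates the ring against a second attack.

Step 2
Reactants: 3 2,4,6-trimethoxy-3-methylbenzaldehyde
Product: 4 2,6-dihydroxy-4-methoxy-3-methylbenzaldehyde
Conditions: AlCl3 (4 equiv), PhCl, 70 °C; then 2 M HCl, 0 °C
Reagents that add atoms: none
Why: Chelation-controlled Lewis acid ether cleavage, in which aluminium bound to the formyl oxygen activates only the two ortho methyl ethers (C2, C6) while the para OMe has no neighbouring carbonyl group, as in the classical partial demethylation of 2,4,6-trimethoxyaryl carbonyl compounds to their 2,6-dihydroxy-4-methoxy forms.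

Step 3
Reactants: 4 2,6-dihydroxy-4-methoxy-3-methylbenzaldehyde
Product: 5 3-butanoyl-2,6-dihydroxy-4-methoxy-5-methylbenzaldehyde
Conditions: butanoic anhydride (1.5 equiv), BF3·OEt2 (4 equiv), 50 °C; then MeOH–H2O, 60 °C
Reagents that add atoms: butanoic anhydride CCCC(=O)OC(=O)CCC
Why: BF3-promoted Friedel–Crafts C-acylation of the type that turns monoacyl- into diacylphloroglucinols, where C5 of 4 is the only aromatic C–H left, the ring still carries three oxygen donors, BF3 leaves aryl methyl ethers intact, and boron chelates, O-butanoates or acylals are hydrolysed in the work-up.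

Step 4
Reactants: 5 3-butanoyl-2,6-dihydroxy-4-methoxy-5-methylbenzaldehyde
Product: 7 1-{3-[(dimethylamino)methyl]-2,4-dihydroxy-6-methoxy-5-methylphenyl}butan-1-one, via iminium phenolate 6 (not isolated)
Conditions: Me2NH (2 M in THF, 1.5 equiv), NaBH(OAc)3 (1.5 equiv), AcOH (cat.), THF, 0 °C to rt; aqueous work-up at pH 7
Reagents that add atoms: dimethylamine CNC
Why: Reductive amination, in which the formyl group condenses with Me2NH to the iminium phenolate 6 that triacetoxyborohydride reduces, while the hydrogen-bonded, doubly ortho-substituted aryl ketone forms no iminium ion and is inert to this hydride.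

Step 5
Reactants: 8 phloroglucinol
Product: 9 phlorobutyrophenone, 1-(2,4,6-trihydroxyphenyl)butan-1-one
Conditions: butanoyl chloride (1.0 equiv), AlCl3 (3.5 equiv), CH2Cl2–PhNO2, 40 °C; then ice/2 M HCl
Reagents that add atoms: butanoyl chloride CCCC(=O)Cl
Why: Friedel–Crafts acylation of a threefold symmetric arene, in which the first acyl group deactivates the ring, so one equivalent of acid chloride should stop at the monoketone.

Step 6
Reactants: 7 1-{3-[(dimethylamino)methyl]-2,4-dihydroxy-6-methoxy-5-methylphenyl}butan-1-one (2.1 equiv); 9 phlorobutyrophenone (1.0 equiv)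
Product: 12 Agrimol C, via o-quinone methide 10 (not isolated), via monobenzylated phlorobutyrophenone 11 (not isolated)
Conditions: 1,4-dioxane, 100 °C, slow N2 stream to carry off Me2NH
Reagents that add atoms: none
Why: Proton transfer from the vinylogous acid 9 to the benzylic amine of 7 and retro-Mannich loss of Me2NH give o-quinone methide 10, the phenolate of 9 adds through C3 (Michael addition, both rings rearomatise) to give 11, and the same sequence at C5 gives 12, so both C(ring B)–CH2 bonds are made and three rings are joined in one operation. The closest known reaction type is the thermal alkylation of acylphloroglucinols, 4-hydroxypyrones and related C–H acids with phenolic Mannich bases via o-quinone methides, which also mirrors the presumed biosynthesis of methylene-bridged phloroglucinols. No ring is closed and no stereocentre is created. The step needs hetero- over homo-coupling and exactly two alkylations: 7 has no aromatic C–H and cannot act as nucleophile, 9 has no benzylic leaving group and cannot act as electrophile, and 9 offers only C3–H and C5–H, so the count stops at two. O-alkylation of phenols by 10 is reversible and should drain to the C-alkylated products. Removal of Me2NH keeps the medium near neutral, which should hold back retro-Michael exchange of the bridges.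

## Compound list

1 | 2,4,6-trimethoxytoluene (1,3,5-trimethoxy-2-methylbenzene) | COc1cc(OC)c(C)c(OC)c1 | starting material
2 | N,N-dimethyl-1-(2,4,6-trimethoxy-3-methylphenyl)methaniminium chloride | COc1cc(OC)c(C=[N+](C)C)c(OC)c1C.[Cl-] | intermediate
3 | 2,4,6-trimethoxy-3-methylbenzaldehyde | COc1cc(OC)c(C=O)c(OC)c1C | intermediate
4 | 2,6-dihydroxy-4-methoxy-3-methylbenzaldehyde | COc1cc(O)c(C=O)c(O)c1C | intermediate
5 | 3-butanoyl-2,6-dihydroxy-4-methoxy-5-methylbenzaldehyde | CCCC(=O)c1c(O)c(C=O)c(O)c(C)c1OC | intermediate
6 | iminium phenolate of 5 with dimethylamine (zwitterion) | C[N+](C)=Cc1c([O-])c(C)c(OC)c(C(=O)CCC)c1O | intermediate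
7 | 1-{3-[(dimethylamino)methyl]-2,4-dihydroxy-6-methoxy-5-methylphenyl}butan-1-one | CCCC(=O)c1c(O)c(CN(C)C)c(O)c(C)c1OC | intermediate
8 | phloroglucinol (benzene-1,3,5-triol) | Oc1cc(O)cc(O)c1 | starting material
9 | phlorobutyrophenone, 1-(2,4,6-trihydroxyphenyl)butan-1-one | CCCC(=O)c1c(O)cc(O)cc1O | intermediate
10 | 4-butanoyl-5-hydroxy-3-methoxy-2-methyl-6-methylidenecyclohexa-2,4-dien-1-one (o-quinone methide) | C=C1C(=O)C(C)=C(OC)C(C(=O)CCC)=C1O | intermediate
11 | 1-{3-[(3-butanoyl-2,6-dihydroxy-4-methoxy-5-methylphenyl)methyl]-2,4,6-trihydroxyphenyl}butan-1-one | CCCC(=O)c1c(O)cc(O)c(Cc2c(O)c(C)c(OC)c(C(=O)CCC)c2O)c1O | intermediate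
12 | Agrimol C, 1-{3,5-bis[(3-butanoyl-2,6-dihydroxy-4-methoxy-5-methylphenyl)methyl]-2,4,6-trihydroxyphenyl}butan-1-one (achiral) | CCCC(=O)c1c(O)c(Cc2c(O)c(C)c(OC)c(C(=O)CCC)c2O)c(O)c(Cc2c(O)c(C)c(OC)c(C(=O)CCC)c2O)c1O | target

## Step count and risks

Total step count: 6. Longest linear sequence: 5 (steps 1, 2, 3, 4, 6).

**Step 6.**
- What may go wrong: the second benzylation may lag behind the first. At 100 °C residual amine may also promote retro-Michael opening of bridges already formed, so that ring units are exchanged.
- Fallback: cationic instead of anionic bridge formation, setting out from 5 and coming back at 12. NaBH4 in THF–EtOH at −20 °C should reduce only the formyl group to the benzylic alcohol 1-[2,4-dihydroxy-3-(hydroxymethyl)-6-methoxy-5-methylphenyl]butan-1-one F1. Two equivalents of F1 and one of 9 are then joined by acid-catalysed dehydrative Friedel–Crafts benzylation (cat. TsOH, dioxane, 20 °C). This medium is free of base, so the retro-Michael path is closed.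

**Step 3.**
- What may go wrong: acylation of the formyl-deactivated ring may be sluggish. Acid-induced self-condensation of the aldehyde with the open ring position, or loss of the formyl group, may then compete.
- Fallback: the order of bridging and acylation is inverted, setting out from 4 and coming back at 12.
  - Reductive amination of 4 (Me2NH, NaBH(OAc)3) gives 2-[(dimethylamino)methyl]-5-methoxy-4-methylbenzene-1,3-diol F2.
  - Heating two equivalents of F2 with 9 in dioxane gives 1-{3,5-bis[(2,6-dihydroxy-4-methoxy-3-methylphenyl)methyl]-2,4,6-trihydroxyphenyl}butan-1-one F3. Only the more acidic 9 is ionised there, so it outruns the neutral outer rings as nucleophile.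
  - A twofold Friedel–Crafts butanoylation (butanoic acid, BF3·OEt2, rt to 40 °C) at the only two aromatic C–H bonds of F3 then gives 12.

**Step 2.**
- What may go wrong: regiocontrol may be lost in the second ether cleavage through attack on the para OMe, or cleavage may stop after the first ortho ether.
- Fallback: exhaustive cleavage followed by selective re-methylation, setting out from 3 and coming back at 4. BBr3 (excess, CH2Cl2, −78 °C to rt) removes all three methyl groups to give 2,4,6-trihydroxy-3-methylbenzaldehyde F4. One equivalent of Me2SO4 with K2CO3 in acetone then methylates the C4 hydroxyl. That hydroxyl is para to the formyl group, is not hydrogen-bonded to it, and is the most acidic.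

## Further compounds

F1 | step 6 | 1-[2,4-dihydroxy-3-(hydroxymethyl)-6-methoxy-5-methylphenyl]butan-1-one | CCCC(=O)c1c(O)c(CO)c(O)c(C)c1OC
F2 | step 3 | 2-[(dimethylamino)methyl]-5-methoxy-4-methylbenzene-1,3-diol | CN(C)Cc1c(O)cc(OC)c(C)c1O
F3 | step 3 | 1-{3,5-bis[(2,6-dihydroxy-4-methoxy-3-methylphenyl)methyl]-2,4,6-trihydroxyphenyl}butan-1-one | CCCC(=O)c1c(O)c(Cc2c(O)cc(OC)c(C)c2O)c(O)c(Cc2c(O)cc(OC)c(C)c2O)c1O
F4 | step 2 | 2,4,6-trihydroxy-3-methylbenzaldehyde | Cc1c(O)cc(O)c(C=O)c1O
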